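**Plan**
Cedrane numbering is used: C-1 spiro quaternary carbon, C-2 (bears CHO), ring A = cyclopentane C-1 to C-5, C-6 CMe2, C-7 bridgehead CH, C-8=C-9 (CO2H on C-8), C-10 (acyloxy), C-11 CH2 bridge.
Cuts: first the C-10 ester, then C-1–C-11 and C-7–C-8 together. The ring C-1/C-10/C-9/C-8/C-7/C-11, with oxygen on C-10 and the C-8=C-9 enoate, is a 2-silyloxy-diene Diels–Alder adduct after Saegusa oxidation, and the bridge C-5–C-6 is a built-in two-atom tether that carries the vinyl dienophile.
Forward: ring A from 3-ethoxycyclopentenone; one intramolecular [4+2] then closes the cyclopentane C-1/C-5/C-6/C-7/C-11 and the cyclohexene at once (bicyclo[3.2.1]octene); then enone, C-10 carbinol, acylation with the separately made Z-hydroxy acid, global unmasking.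
Stereochemistry: C-5 from asymmetric copper-hydride conjugate reduction; C-2 by thermodynamic trans placement next to C-1 on the monocycle; C-1 and C-7 relayed from C-5 through the tether; C-10 by CBS reduction; Z-alkene by Wittig reaction.

Key step: step 12

Remark: the ligand and catalyst antipodes in steps 4 and 14 are named from the usual stereochemical models; the opposite antipode would be used if the sense of induction proves reversed.

Step 1
Reactants: 1 sorbic acid; 2 2-(trimethylsilyl)ethanol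
Product: 3 2-(trimethylsilyl)ethyl (2E,4E)-hexa-2,4-dienoate
Conditions: DCC, DMAP (cat.), CH2Cl2, 0 °C to rt
Reagents that add atoms: none
Why: Steglich esterification of the dienoic acid with a primary alcohol should be clean and installs the acid-labile ester that is carried to the last step.

Step 2
Reactants: 3 2-(trimethylsilyl)ethyl (2E,4E)-hexa-2,4-dienoate
Product: 5 2-(trimethylsilyl)ethyl (2E)-4-oxobut-2-enoate, via secondary ozonide 4 (not isolated)
Conditions: O3 (1 equiv), CH2Cl2, −78 °C; then Me2S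
Reagents that add atoms: ozone, [O-][O+]=O
Why: Alkene ozonolysis should occur at the distal, more electron-rich 4,5-alkene (the 2,3-alkene is deactivated by the ester), and reductive work-up leaves the (E)-enal.

Step 3
Reactants: 6 3-ethoxycyclopent-2-en-1-one; 7 (3-methylbut-2-en-1-yl)magnesium chloride
Product: 9 3-(2-methylbut-3-en-2-yl)cyclopent-2-en-1-one, via chloromagnesium alkoxide 8 (not isolated)
Conditions: THF, −78 to 0 °C; then 1 M HCl
Reagents that add atoms: water, O
Why: Stork–Danheiser sequence, in which the prenyl Grignard reagent adds to the vinylogous ester through its γ-carbon (six-membered SE2′ transition state) to create the quaternary C-6, and acid hydrolysis with loss of water transposes the carbonyl.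

Step 4
Reactants: 9 3-(2-methylbut-3-en-2-yl)cyclopent-2-en-1-one; 5 2-(trimethylsilyl)ethyl (2E)-4-oxobut-2-enoate
Product: 12 2-(trimethylsilyl)ethyl (2E)-4-hydroxy-4-[(1R,2R)-2-(2-methylbut-3-en-2-yl)-5-oxocyclopentyl]but-2-enoate, via silyl enol ether 10 (not isolated), via silyl aldol ether 11 (not isolated)
Conditions: CuCl (3 mol %), NaOt-Bu (3 mol %), (R)-DTBM-SEGPHOS (3 mol %), PhMe2SiH, PhMe, −20 °C; then 5, Sc(OTf)3 (10 mol %), CH2Cl2, −78 °C; 1 M HCl, THF
Reagents that add atoms: none
Why: Copper hydride–bisphosphine asymmetric conjugate reduction should set the ring stereocenter (R, the future C-5) under ligand control and give the regiodefined silyl enol ether, whose Mukaiyama aldol addition occurs anti to the neighbouring tertiary-alkyl group (2,3-trans); the carbinol center is oxidized later and needs no control.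

Step 5
Reactants: 12 aldol adduct
Product: 13 2-(trimethylsilyl)ethyl (2E)-4-[(tert-butyldimethylsilyl)oxy]-4-[(1R,2R)-2-(2-methylbut-3-en-2-yl)-5-oxocyclopentyl]but-2-enoate
Conditions: TBSOTf, 2,6-lutidine, CH2Cl2, −78 °C
Reagents that add atoms: tert-butyldimethylsilyl triflate, CC(C)(C)[Si](C)(C)OS(=O)(=O)C(F)(F)F
Why: Silylation of the secondary alcohol with the silyl triflate at low temperature should avoid retro-aldol cleavage of the β-hydroxy ketone.

Step 6
Reactants: 13 silyl ether ketone
Product: 14 2-(trimethylsilyl)ethyl (2E)-4-[(tert-butyldimethylsilyl)oxy]-4-[(1S,5R)-2-(methoxymethylidene)-5-(2-methylbut-3-en-2-yl)cyclopentyl]but-2-enoate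
Conditions: Ph3P(CH2OMe)Cl, KN(SiMe3)2, THF, −78 to 0 °C
Reagents that add atoms: (methoxymethyl)triphenylphosphonium chloride, COC[P+](c1ccccc1)(c1ccccc1)c1ccccc1.[Cl-]
Why: Wittig methoxymethylenation of the cyclopentanone adds the carbon that becomes the formyl carbon C-12, and the enoate and silyl ether should be inert to the alkoxy ylide at low temperature.

Step 7
Reactants: 14 enol ether
Product: 15 2-(trimethylsilyl)ethyl (2E)-4-[(tert-butyldimethylsilyl)oxy]-4-[(1S,2S,5R)-2-formyl-5-(2-methylbut-3-en-2-yl)cyclopentyl]but-2-enoate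
Conditions: TsOH·H2O (10 mol %), acetone–H2O, 0 °C to rt; then DBU (0.2 equiv), CH2Cl2, rt
Reagents that add atoms: water, O
Why: Enol ether hydrolysis followed by base equilibration through the aldehyde enolate should place the formyl group trans to the neighbouring side chain and hence cis to the tertiary-alkyl group, the thermodynamically preferred all-trans arrangement that fixes C-2 relative to C-5.

Step 8
Reactants: 15 aldehyde
Product: 16 2-(trimethylsilyl)ethyl (2E)-4-[(tert-butyldimethylsilyl)oxy]-4-[(1S,2S,5R)-2-(1,3-dioxolan-2-yl)-5-(2-methylbut-3-en-2-yl)cyclopentyl]but-2-enoate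
Conditions: (Me3SiOCH2)2, Me3SiOTf (5 mol %), CH2Cl2, −78 °C
Reagents that add atoms: 1,2-bis(trimethylsilyloxy)ethane, C[Si](C)(C)OCCO[Si](C)(C)C
Why: Noyori acetalization masks the epimerizable aldehyde under aprotic low-temperature conditions that should not touch the new C-2 center or the silyl ether.

Step 9
Reactants: 16 acetal silyl ether
Product: 17 2-(trimethylsilyl)ethyl (2E)-4-[(1S,2S,5R)-2-(1,3-dioxolan-2-yl)-5-(2-methylbut-3-en-2-yl)cyclopentyl]-4-hydroxybut-2-enoate
Conditions: HF·pyridine, pyridine, THF, 0 °C to rt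
Reagents that add atoms: none
Why: Buffered fluoride desilylation should free the secondary alcohol while the dioxolane and the 2-(trimethylsilyl)ethyl ester survive.

Step 10
Reactants: 17 allylic alcohol
Product: 18 2-(trimethylsilyl)ethyl (2E)-4-[(1S,2S,5R)-2-(1,3-dioxolan-2-yl)-5-(2-methylbut-3-en-2-yl)cyclopentyl]-4-oxobut-2-enoate
Conditions: Dess–Martin periodinane, NaHCO3, CH2Cl2, 0 °C
Reagents that add atoms: none
Why: Dess–Martin oxidation of the allylic alcohol should give the 4-oxo-enoate without affecting the acetal or the alkenes.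

Step 11
Reactants: 18 ketone
Product: 19 2-(trimethylsilyl)ethyl (2E,4Z)-4-[(tert-butyldimethylsilyl)oxy]-4-[(2S,5S)-2-(1,3-dioxolan-2-yl)-5-(2-methylbut-3-en-2-yl)cyclopentylidene]but-2-enoate
Conditions: TBSOTf, Et3N, CH2Cl2, −78 to −20 °C
Reagents that add atoms: tert-butyldimethylsilyl triflate, CC(C)(C)[Si](C)(C)OS(=O)(=O)C(F)(F)F
Why: Soft enolization at the only enolizable α-position gives the cross-conjugated 2-silyloxy diene, in which the bulky silyloxy group is expected to lie syn to the smaller acetal-bearing ring carbon so that the enoate arm is syn to the carbon that carries the vinyl tether (Z isomer), the geometry the cycloaddition needs.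

Step 12
Reactants: 19 silyl dienol ether
Product: 20 2-(trimethylsilyl)ethyl 10-[(tert-butyldimethylsilyl)oxy]-12,12-(ethane-1,2-diyldioxy)cedr-9-en-15-oate
Conditions: PhMe (0.01 M), BHT, Et3N (0.1 equiv), 14 kbar, 100 °C
Reagents that add atoms: none
Why: Proposed new method: a pressure-accelerated intramolecular Diels–Alder reaction in which the 2-silyloxy diene C-1=C-10–C-9=C-8 and the vinyl group C-7=C-11 are linked only by the two-atom tether C-5–C-6, so the fused mode (a cyclobutane) is impossible and the concerted but asynchronous [4+2] must be bridged, C-11 bonding to C-1 and C-7 to C-8. The closest known reaction types are the intramolecular Diels–Alder reaction of 2-silyloxy dienes with unactivated alkenes (fused mode, longer tethers) and the intramolecular ketene–alkene [2+2] cycloaddition across a two-atom tether, which closes the same bridged five-membered ring. The cyclopentane C-1/C-5/C-6/C-7/C-11 closes exo at the diene terminus C-1 and endo at the vinyl group, a 5-endo approach that the long forming bond of a cycloaddition transition state should tolerate, while the cyclohexene C-1/C-10/C-9/C-8/C-7/C-11 is the ordinary six-membered Diels–Alder ring; together they give the bicyclo[3.2.1]octene. C-1 and C-7 are controlled by C-5, because the short tether lets C-11 reach only the face of C-1 that carries C-6, and C-8 (hydrogen inside, ester outside on the E-enoate) is transient. The step needs the Z enol ether and must outrun unimolecular side reactions: allylic 1,3-strain holds the tertiary-alkyl arm axial over the diene, the competing Cope rearrangement of the 1,5-diene is a reversible, uphill retro-silyloxy-Cope process, and high pressure favors the cycloaddition (large negative activation volume) over [1,5]-hydrogen shifts, with high dilution against dimerization.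

Step 13
Reactants: 20 tricyclic silyl enol ether
Product: 21 2-(trimethylsilyl)ethyl 12,12-(ethane-1,2-diyldioxy)-10-oxocedr-8-en-15-oate
Conditions: Pd(OAc)2 (1.1 equiv), MeCN, 40 °C
Reagents that add atoms: none
Why: Saegusa–Ito oxidation of the silyl enol ether placed regiospecifically by the cycloaddition should give the palladium enolate, and β-hydride elimination of the C-8 hydrogen gives the enone and erases the transient C-8 center.

Step 14
Reactants: 21 enone
Product: 22 2-(trimethylsilyl)ethyl (10S)-12,12-(ethane-1,2-diyldioxy)-10-hydroxycedr-8-en-15-oate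
Conditions: (R)-2-methyl-CBS-oxazaborolidine (20 mol %), catecholborane, PhMe, −78 °C
Reagents that add atoms: none
Why: Corey–Bakshi–Shibata reduction should give 1,2-reduction under reagent control, with the catalyst antipode chosen to deliver hydride to the carbonyl face syn to the C-11 bridge and so place the 10-oxygen anti to C-11 (10S).

Step 15
Reactants: 23 7-bromoheptan-1-ol
Product: 24 [(7-bromoheptyl)oxy](tert-butyl)dimethylsilane
Conditions: TBSCl, imidazole, DMF, rt
Reagents that add atoms: tert-butyldimethylsilyl chloride, CC(C)(C)[Si](C)(C)Cl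
Why: Standard silylation protects the primary alcohol that must not compete in the later esterification.

Step 16
Reactants: 24 bromo silyl ether
Product: 25 {7-[(tert-butyldimethylsilyl)oxy]heptyl}triphenylphosphonium bromide
Conditions: PPh3, MeCN, 80 °C
Reagents that add atoms: triphenylphosphine, c1ccc(cc1)P(c1ccccc1)c1ccccc1
Why: SN2 displacement of the primary bromide by the phosphine gives the Wittig salt.

Step 17
Reactants: 25 phosphonium bromide; 26 methyl 9-oxononanoate
Product: 28 methyl (9Z)-16-[(tert-butyldimethylsilyl)oxy]hexadec-9-enoate, via phosphorus ylide 27 (not isolated)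
Conditions: NaN(SiMe3)2, THF, −78 °C; then 26, −78 °C to rt
Reagents that add atoms: none
Why: Wittig reaction of a non-stabilized ylide under lithium-free conditions should give the Z-alkene through kinetic cis-oxaphosphetane formation.

Step 18
Reactants: 28 methyl ester
Product: 29 (9Z)-16-[(tert-butyldimethylsilyl)oxy]hexadec-9-enoic acid
Conditions: LiOH, THF–MeOH–H2O, rt; then 1 M HCl to pH 4, 0 °C
Reagents that add atoms: lithium hydroxide, [Li+].[OH-]
Why: Saponification of the unhindered methyl ester should leave the primary silyl ether and the Z-alkene untouched.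

Step 19
Reactants: 22 allylic alcohol; 29 protected hydroxy acid
Product: 31 2-(trimethylsilyl)ethyl (10S)-10-{[(9Z)-16-[(tert-butyldimethylsilyl)oxy]hexadec-9-enoyl]oxy}-12,12-(ethane-1,2-diyldioxy)cedr-8-en-15-oate, via mixed anhydride 30 (not isolated)
Conditions: 2,4,6-trichlorobenzoyl chloride, Et3N, THF, rt; then 22, DMAP, PhMe, 40 °C
Reagents that add atoms: none
Why: Yamaguchi esterification should acylate the hindered secondary allylic alcohol through the mixed anhydride and DMAP with retention at C-10.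

Step 20
Reactants: 31 fully protected ester
Product: 32 (10S)-10-{[(9Z)-16-hydroxyhexadec-9-enoyl]oxy}-12-oxocedr-8-en-15-oic acid (CNP0214056.2)
Conditions: CF3CO2H–CH2Cl2–H2O (10:10:1), 0 °C to rt
Reagents that add atoms: water, O
Why: Aqueous trifluoroacetic acid should remove the three acid-labile groups in one operation (β-silyl fragmentation of the 2-(trimethylsilyl)ethyl ester, silyl ether cleavage, acetal hydrolysis) under non-basic conditions that spare the allylic ester and the epimerizable formyl center.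

**Compound list**
1 | (2E,4E)-hexa-2,4-dienoic acid (sorbic acid) | C/C=C/C=C/C(=O)O | starting material
2 | 2-(trimethylsilyl)ethanol | C[Si](C)(C)CCO | starting material
3 | 2-(trimethylsilyl)ethyl (2E,4E)-hexa-2,4-dienoate | C/C=C/C=C/C(=O)OCC[Si](C)(C)C | intermediate
4 | 2-(trimethylsilyl)ethyl (2E)-3-(5-methyl-1,2,4-trioxolan-3-yl)prop-2-enoate (secondary ozonide, ring stereoisomers, not isolated) | CC1OOC(O1)/C=C/C(=O)OCC[Si](C)(C)C | intermediate
5 | 2-(trimethylsilyl)ethyl (2E)-4-oxobut-2-enoate | O=C/C=C/C(=O)OCC[Si](C)(C)C | intermediate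
6 | 3-ethoxycyclopent-2-en-1-one | CCOC1=CC(=O)CC1 | starting material
7 | (3-methylbut-2-en-1-yl)magnesium chloride | CC(C)=CC[Mg]Cl | starting material
8 | chloromagnesium 3-ethoxy-1-(2-methylbut-3-en-2-yl)cyclopent-2-en-1-olate (racemic, not isolated) | CCOC1=CC(CC1)(O[Mg]Cl)C(C)(C)C=C | intermediate
9 | 3-(2-methylbut-3-en-2-yl)cyclopent-2-en-1-one | C=CC(C)(C)C1=CC(=O)CC1 | intermediate
10 | dimethyl{[(3R)-3-(2-methylbut-3-en-2-yl)cyclopent-1-en-1-yl]oxy}phenylsilane (not isolated) | C=CC(C)(C)[C@@H]1CCC(O[Si](C)(C)c2ccccc2)=C1 | intermediate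
11 | 2-(trimethylsilyl)ethyl (2E)-4-{[dimethyl(phenyl)silyl]oxy}-4-[(1R,2R)-2-(2-methylbut-3-en-2-yl)-5-oxocyclopentyl]but-2-enoate (C-4 epimers, not isolated) | C=CC(C)(C)[C@@H]1CCC(=O)[C@H]1C(O[Si](C)(C)c2ccccc2)/C=C/C(=O)OCC[Si](C)(C)C | intermediate
12 | 2-(trimethylsilyl)ethyl (2E)-4-hydroxy-4-[(1R,2R)-2-(2-methylbut-3-en-2-yl)-5-oxocyclopentyl]but-2-enoate (C-4 epimers) | C=CC(C)(C)[C@@H]1CCC(=O)[C@H]1C(O)/C=C/C(=O)OCC[Si](C)(C)C | intermediate
13 | 2-(trimethylsilyl)ethyl (2E)-4-[(tert-butyldimethylsilyl)oxy]-4-[(1R,2R)-2-(2-methylbut-3-en-2-yl)-5-oxocyclopentyl]but-2-enoate (C-4 epimers) | C=CC(C)(C)[C@@H]1CCC(=O)[C@H]1C(O[Si](C)(C)C(C)(C)C)/C=C/C(=O)OCC[Si](C)(C)C | intermediate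
14 | 2-(trimethylsilyl)ethyl (2E)-4-[(tert-butyldimethylsilyl)oxy]-4-[(1S,5R)-2-(methoxymethylidene)-5-(2-methylbut-3-en-2-yl)cyclopentyl]but-2-enoate (enol ether E/Z mixture, C-4 epimers) | C=CC(C)(C)[C@@H]1CCC(=COC)[C@H]1C(O[Si](C)(C)C(C)(C)C)/C=C/C(=O)OCC[Si](C)(C)C | intermediate
15 | 2-(trimethylsilyl)ethyl (2E)-4-[(tert-butyldimethylsilyl)oxy]-4-[(1S,2S,5R)-2-formyl-5-(2-methylbut-3-en-2-yl)cyclopentyl]but-2-enoate (all-trans ring, C-4 epimers) | C=CC(C)(C)[C@@H]1CC[C@H](C=O)[C@H]1C(O[Si](C)(C)C(C)(C)C)/C=C/C(=O)OCC[Si](C)(C)C | intermediate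
16 | 2-(trimethylsilyl)ethyl (2E)-4-[(tert-butyldimethylsilyl)oxy]-4-[(1S,2S,5R)-2-(1,3-dioxolan-2-yl)-5-(2-methylbut-3-en-2-yl)cyclopentyl]but-2-enoate (C-4 epimers) | C=CC(C)(C)[C@@H]1CC[C@H](C2OCCO2)[C@H]1C(O[Si](C)(C)C(C)(C)C)/C=C/C(=O)OCC[Si](C)(C)C | intermediate
17 | 2-(trimethylsilyl)ethyl (2E)-4-[(1S,2S,5R)-2-(1,3-dioxolan-2-yl)-5-(2-methylbut-3-en-2-yl)cyclopentyl]-4-hydroxybut-2-enoate (C-4 epimers) | C=CC(C)(C)[C@@H]1CC[C@H](C2OCCO2)[C@H]1C(O)/C=C/C(=O)OCC[Si](C)(C)C | intermediate
18 | 2-(trimethylsilyl)ethyl (2E)-4-[(1S,2S,5R)-2-(1,3-dioxolan-2-yl)-5-(2-methylbut-3-en-2-yl)cyclopentyl]-4-oxobut-2-enoate | C=CC(C)(C)[C@@H]1CC[C@H](C2OCCO2)[C@H]1C(=O)/C=C/C(=O)OCC[Si](C)(C)C | intermediate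
19 | 2-(trimethylsilyl)ethyl (2E,4Z)-4-[(tert-butyldimethylsilyl)oxy]-4-[(2S,5S)-2-(1,3-dioxolan-2-yl)-5-(2-methylbut-3-en-2-yl)cyclopentylidene]but-2-enoate | C=CC(C)(C)[C@@H]1CC[C@H](C2OCCO2)/C1=C(O[Si](C)(C)C(C)(C)C)/C=C/C(=O)OCC[Si](C)(C)C | intermediate
20 | 2-(trimethylsilyl)ethyl 10-[(tert-butyldimethylsilyl)oxy]-12,12-(ethane-1,2-diyldioxy)cedr-9-en-15-oate (C-1, C-2, C-5, C-7 as in the target; 8-H syn to the C-5/C-6 bridge) | CC1(C)[C@H]2C[C@@]3(C(O[Si](C)(C)C(C)(C)C)=C[C@@H]2C(=O)OCC[Si](C)(C)C)[C@@H](C4OCCO4)CC[C@@H]13 | intermediate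
21 | 2-(trimethylsilyl)ethyl 12,12-(ethane-1,2-diyldioxy)-10-oxocedr-8-en-15-oate (C-1, C-2, C-5, C-7 as in the target) | CC1(C)[C@H]2C[C@@]3(C(=O)C=C2C(=O)OCC[Si](C)(C)C)[C@@H](C4OCCO4)CC[C@@H]13 | intermediate
22 | 2-(trimethylsilyl)ethyl (10S)-12,12-(ethane-1,2-diyldioxy)-10-hydroxycedr-8-en-15-oate | CC1(C)[C@H]2C[C@@]3([C@@H](O)C=C2C(=O)OCC[Si](C)(C)C)[C@@H](C4OCCO4)CC[C@@H]13 | intermediate
23 | 7-bromoheptan-1-ol | OCCCCCCCBr | starting material
24 | [(7-bromoheptyl)oxy](tert-butyl)dimethylsilane | BrCCCCCCCO[Si](C)(C)C(C)(C)C | intermediate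
25 | {7-[(tert-butyldimethylsilyl)oxy]heptyl}triphenylphosphonium bromide | CC(C)(C)[Si](C)(C)OCCCCCCC[P+](c1ccccc1)(c1ccccc1)c1ccccc1.[Br-] | intermediate
26 | methyl 9-oxononanoate | COC(=O)CCCCCCCC=O | starting material
27 | {7-[(tert-butyldimethylsilyl)oxy]heptylidene}triphenylphosphorane (not isolated) | CC(C)(C)[Si](C)(C)OCCCCCCC=P(c1ccccc1)(c1ccccc1)c1ccccc1 | intermediate
28 | methyl (9Z)-16-[(tert-butyldimethylsilyl)oxy]hexadec-9-enoate | COC(=O)CCCCCCC/C=C\CCCCCCO[Si](C)(C)C(C)(C)C | intermediate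
29 | (9Z)-16-[(tert-butyldimethylsilyl)oxy]hexadec-9-enoic acid | OC(=O)CCCCCCC/C=C\CCCCCCO[Si](C)(C)C(C)(C)C | intermediate
30 | (9Z)-16-[(tert-butyldimethylsilyl)oxy]hexadec-9-enoic 2,4,6-trichlorobenzoic anhydride (not isolated) | O=C(CCCCCCC/C=C\CCCCCCO[Si](C)(C)C(C)(C)C)OC(=O)c1c(Cl)cc(Cl)cc1Cl | intermediate
31 | 2-(trimethylsilyl)ethyl (10S)-10-{[(9Z)-16-[(tert-butyldimethylsilyl)oxy]hexadec-9-enoyl]oxy}-12,12-(ethane-1,2-diyldioxy)cedr-8-en-15-oate | CC1(C)[C@H]2C[C@@]3([C@@H](OC(=O)CCCCCCC/C=C\CCCCCCO[Si](C)(C)C(C)(C)C)C=C2C(=O)OCC[Si](C)(C)C)[C@@H](C4OCCO4)CC[C@@H]13 | intermediate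
32 | (10S)-10-{[(9Z)-16-hydroxyhexadec-9-enoyl]oxy}-12-oxocedr-8-en-15-oic acid (CNP0214056.2) | CC1(C)[C@H]2C[C@@]3([C@@H](OC(=O)CCCCCCC/C=C\CCCCCCO)C=C2C(=O)O)[C@@H](C=O)CC[C@@H]13 | target

**Count and risks**
Total steps: 20. Longest linear sequence: 15 steps (steps 1, 2, 4 to 14, 19, 20).

Step 12 (riskiest). The bridged transition state may be too strained for an unactivated vinyl group, so that [1,5]-hydrogen shift, dimerization or desilylation of the diene takes over. A polar, stepwise closure of the same two bonds by known reaction types would set out from alcohol 17. Dehydration with the Burgess reagent (PhH, 50 °C) would give the exocyclic dienoate F1, and Tsuji–Wacker oxidation of the vinyl group (PdCl2, CuCl, O2, DMF–H2O) the methyl ketone F2. LiN(SiMe3)2 (THF, −78 to 0 °C) would then bring about intramolecular 1,6-Michael addition of the methyl-ketone enolate carbon (C-11) to the diene terminus C-1, followed by aldol closure of the dienolate α-carbon C-8 onto the C-7 ketone (Michael–aldol annulation), to give the bridgehead alcohol F3. Acylation with methyl chlorooxoacetate (DMAP, pyridine) to the oxalate F4 and radical deoxygenation (Bu3SnH, AIBN, PhMe, 110 °C) would give the cedr-9-ene ester F5. A singlet-oxygen ene reaction at C-10 with shift of the alkene to C-8=C-9 (O2, tetraphenylporphyrin, light), then Kornblum–DeLaMare dehydration of the allylic hydroperoxide (Ac2O, Et3N), would return to the route at enone 21.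

Step 11. Enolization of the hindered methine may be sluggish, or the enol ether may form mainly with the unreactive E geometry. Ketone 18 would instead be acetylated under acid catalysis with reversible enolization (isopropenyl acetate, TsOH, 90 °C; thermodynamic control, the E isomer recycled under the same conditions) to the dienyl acetate F6. Its cycloaddition under the conditions of step 12 would give the tricyclic enol acetate F7. Tin-enolate formation and palladium-catalyzed dehydrogenation (Bu3SnOMe, Pd(OAc)2 cat., allyl methyl carbonate, MeCN, 80 °C) would return to the route at enone 21.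

Step 14. Facial selectivity at C-10 may be poor or reversed, because the acetal-bearing C-2 substituent shields the face syn to C-11 and may override the catalyst. The enone 21 would then be reduced from the open face (NaBH4, CeCl3·7H2O, MeOH, −78 °C) to the 10-epi alcohol F8, and the ester formed with inversion by Mitsunobu reaction with acid 29 (PPh3, DIAD, PhMe, 0 °C), returning to the route at ester 31.

Further compounds
F1 | step 12 | 2-(trimethylsilyl)ethyl (2E)-4-[(2S,5S)-2-(1,3-dioxolan-2-yl)-5-(2-methylbut-3-en-2-yl)cyclopentylidene]but-2-enoate (geometrical isomers at the exocyclic alkene) | C=CC(C)(C)[C@@H]1CC[C@H](C2OCCO2)C1=C/C=C/C(=O)OCC[Si](C)(C)C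
F2 | step 12 | 2-(trimethylsilyl)ethyl (2E)-4-[2-(1,3-dioxolan-2-yl)-5-(2-methyl-3-oxobutan-2-yl)cyclopentylidene]but-2-enoate (ring configuration as in F1) | CC(=O)C(C)(C)[C@@H]1CC[C@H](C2OCCO2)C1=C/C=C/C(=O)OCC[Si](C)(C)C
F3 | step 12 | 2-(trimethylsilyl)ethyl 12,12-(ethane-1,2-diyldioxy)-7-hydroxycedr-9-en-15-oate (C-8 epimers; C-1, C-2, C-5 as in the target) | CC1(C)[C@@]2(O)C[C@@]3(C=CC2C(=O)OCC[Si](C)(C)C)[C@@H](C4OCCO4)CC[C@@H]13
F4 | step 12 | 2-(trimethylsilyl)ethyl 12,12-(ethane-1,2-diyldioxy)-7-[(methoxyoxalyl)oxy]cedr-9-en-15-oate (C-8 epimers) | CC1(C)[C@@]2(OC(=O)C(=O)OC)C[C@@]3(C=CC2C(=O)OCC[Si](C)(C)C)[C@@H](C4OCCO4)CC[C@@H]13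
F5 | step 12 | 2-(trimethylsilyl)ethyl 12,12-(ethane-1,2-diyldioxy)cedr-9-en-15-oate (C-8 epimers) | CC1(C)[C@H]2C[C@@]3(C=CC2C(=O)OCC[Si](C)(C)C)[C@@H](C4OCCO4)CC[C@@H]13
F6 | step 11 | 2-(trimethylsilyl)ethyl (2E,4Z)-4-acetoxy-4-[(2S,5S)-2-(1,3-dioxolan-2-yl)-5-(2-methylbut-3-en-2-yl)cyclopentylidene]but-2-enoate | C=CC(C)(C)[C@@H]1CC[C@H](C2OCCO2)/C1=C(OC(C)=O)/C=C/C(=O)OCC[Si](C)(C)C
F7 | step 11 | 2-(trimethylsilyl)ethyl 10-acetoxy-12,12-(ethane-1,2-diyldioxy)cedr-9-en-15-oate | CC1(C)[C@H]2C[C@@]3(C(OC(C)=O)=C[C@@H]2C(=O)OCC[Si](C)(C)C)[C@@H](C4OCCO4)CC[C@@H]13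
F8 | step 14 | 2-(trimethylsilyl)ethyl (10R)-12,12-(ethane-1,2-diyldioxy)-10-hydroxycedr-8-en-15-oate (10-epimer of 22) | CC1(C)[C@H]2C[C@@]3([C@H](O)C=C2C(=O)OCC[Si](C)(C)C)[C@@H](C4OCCO4)CC[C@@H]13
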